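The second end groups stood at 0.162 M in the planned flask, against 0.18 M of first end groups, and I had to decide whether that charge and the time could stay.

- theta: first end groups 0.090 M; second end groups 0.162 M; run made earlier
- flask: first end groups 0.18 M; second end groups 0.162 M; time 4.0 d

theta run (percent of the first end groups charged)

| time / h | links / % | first end groups / % |
|---|---|---|
| 1.50 | 18.5 | 82.5 |
| 2.50 | 26.3 | 73.0 |
| 4.00 | 37.5 | 62.4 |
| 5.00 | 43.6 | 56.4 |
| 8.00 | 58.8 | 41.9 |
| 12.0 | 70.1 | 30.4 |
| 20.0 | 83.2 | 16.4 |

(standard deviation of a reading: 0.5 percentage points)

- what was read earlier has a scatter of 0.5 percentage points, one standard deviation
- a reading or a percentage of links counts all its forms, free or not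
- the reaction counts as stopped when no species that holds the first end groups changes by six tenths of a point or more over the second half of the time

* the state of affairs at 4.0 d: stopped, and by what, or still going (forward and back rates have come level / the second end groups has run out first / it is still moving / all of the first end groups has reacted)
* the links standing at 4.0 d, as a percentage of the first end groups charged
* amount of links if the flask were left three thousand times as long, in percent of the first end groups charged

At the last theta reading, links and first end groups added up to 99.6%. So I counted one link for each first end group and each second end group used. That gave me my rule. The flask's ceiling was 90.0%: the smaller charge as a share of the first end groups charged. The crossing lies at equal charges. In this flask the second end groups were the smaller charge, which made them the limiting reagent.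

The ceiling gave no time, so I read a second-order rate constant, k, from that last theta reading: 0.0137 M⁻¹ min⁻¹. With k, I reckoned links in the flask at 87.2% after 4.0 d, which was 2.8 percentage points under the ceiling. At half that time I reckoned 82.1%. The second half would therefore add 5.1 points, and I expected the flask still to be moving. I kept the charges and the time.

The forecast said it is still moving, with links at 87.2% and finally 90%: “so the reaction is still moving”.

At 4.0 d the state of the flask was this: it is still moving. Links stood at 87.3%, which was 2.7 points under the ceiling, and left far longer they reached 90.0%.

    first end groups + second end groups → links (k = 0.0139 M⁻¹ min⁻¹)
    crystals ⇌ links, rate k2*(cs2 - [links]) while solid is left; crystals form when [links] > cs2 (solubility = 0.120 M, k = 0.0133 min⁻¹)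

The flask also held crystals, 15.3% at 2.00 d and 20.6% at 4.00 d, counted in the links. Their leaving solution made no difference to the conversion of first end groups. The links of this flask at 4.0 d moved by 5 points when its second end groups went down to 0.151 M, with the first end groups and the time held. In the neighbouring flask with 0.041 M of second end groups, the ceiling was 22.8%. That neighbour held 22.8% links at 4.00 d, with 77% of its first end groups left and 0% of its second end groups.

The readings are calculated on assumed constants, noise included.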